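The data come from a simulation from invented constants, noise included.

Late in the alpha run, which is this flask followed so far, the readings stop moving: free starting complex stands at 10% at 25.0 min and 10% at 50.0 min, and complex with one exchanged at 44% and then 41%.

| flask | starting complex | incoming ligand | temperature | remark | time |
|---|---|---|---|---|---|
| alpha | 0.050 M | 2 equiv | 5 °C | the very flask that is asked about, followed so far |  |
| zeta | 0.10 M | 2 equiv | −10 °C | run made earlier |  |
| flask | 0.050 M | 2.00 equiv | 5 °C |  | 80 min |

| run | time / min | complex with one exchanged / % | starting complex / % |
|---|---|---|---|
| alpha | 4.00 | 22 | 63 |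
| alpha | 8.00 | 28 | 41 |
| alpha | 15.0 | 39 | 22 |
| alpha | 25.0 | 44 | 10 |
| alpha | 50.0 | 41 | 10 |
| zeta | 12.0 | 28 | 50 |
| zeta | 25.0 | 37 | 25 |
| zeta | 40.0 | 43 | 11 |
| zeta | 50.0 | 42 | 7 |
| zeta | 60.0 | 45 | 4 |

(each reading ± 1.5 percentage points)

- noon: at 80 min take out 90% of the leaving ligand then present, then wait 2.5 h
- spring: change nothing and wait 2.5 h more
- dusk: at 80 min raise the temperature by 25 K, then wait 2.5 h
- autumn: at 80 min add incoming ligand, 50.0% of the amount charged, then wait 2.5 h

- complex with one exchanged, in percent of the starting complex first charged, at 80 min
- which option adds most complex with one exchanged ("none" when 2 percentage points or less is all one gets) (noon / spring / dusk / autumn / none)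
- complex with one exchanged present, in percent of the starting complex first charged, after noon
- complex with one exchanged present, in percent of the starting complex first charged, after spring

- additions leave the volume as it is
- a reading of starting complex is of its free form alone

With 2 equiv of incoming ligand charged and 44% of product formed, the stop in alpha is no shortage of incoming ligand. Starting complex and product stand side by side, so the first exchange seems to run back about as fast as forward, a quasi-equilibrium. For a step in balance at fixed temperature, product times leaving ligand over starting complex times incoming ligand keeps one value, so product over free starting complex holds still as long as incoming over leaving ligand does. That is the quantity to freeze: the stall ratio, product over free starting complex, read from the two late alpha readings as 4.25. It is a rough reading, since the scatter of 1.5 percentage points falls on numbers near 10%. If free starting complex stays near 10%, my own reckoning for 80 min is 42.5%.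

Beside incoming ligand, free leaving ligand moves the ratio, and the alpha readings say something of it. The part of the charge that is neither free nor product is 31.0% at 8.00 min against 28% of product, and 46.0% at 25.0 min against 44%. I read this missing part as starting complex tied to the leaving ligand that each exchange sets free, and I take the free leaving ligand in alpha to be the smaller share. Taking out 90% of the free part then leaves the tied store to refill it, so I expect noon and spring to end within 2 points of each other. Zeta differs from alpha in both temperature and concentration, so I draw nothing from it for dusk.

The forecast, which parts from this on noon, gave 42.5% (40% to 45%), 47.5% after noon, 42.5% after spring and noon as best, holding that “Removing leaving ligand pulls that 10% forward”.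

The flask gives 39.7% at 80 min, 35.5% after noon and 35.2% after spring, 0.30 points apart, and the best option is dusk, at 9.6 points.

    starting complex + incoming ligand ⇌ leaving ligand + complex with one exchanged (K = 0.0950, k = 0.610 L mol⁻¹ min⁻¹, Ea = 54.0 kJ mol⁻¹, ΔH = −6.00 kJ mol⁻¹)
    complex with one exchanged + incoming ligand ⇌ leaving ligand + complex with two exchanged (K = 0.190, k = 0.0420 L mol⁻¹ min⁻¹, Ea = 63.0 kJ mol⁻¹, ΔH = −47.0 kJ mol⁻¹)
    complex with two exchanged + incoming ligand ⇌ leaving ligand + complex with three exchanged (K = 4.50, k = 0.560 L mol⁻¹ min⁻¹, Ea = 51.0 kJ mol⁻¹, ΔH = 12.0 kJ mol⁻¹)
    complex with three exchanged + incoming ligand ⇌ leaving ligand + complex with four exchanged (K = 1.70, k = 3.70 L mol⁻¹ min⁻¹, Ea = 49.0 kJ mol⁻¹, ΔH = −29.0 kJ mol⁻¹)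
    leaving ligand → by-product carried off (k = 0.180 min⁻¹, Ea = 82.0 kJ mol⁻¹)
    leaving ligand + starting complex ⇌ idle adduct, settled at all times (K = 4300 L mol⁻¹, ΔH = −34.0 kJ mol⁻¹)
    (constants at 5 °C)

At 80 min this flask holds 0.00115 M of free leaving ligand, less than the 0.0212 M in idle adduct, a resting state of the starting complex. The stall ratio on this flask's 8.59% of free starting complex gives 36.5%, which is 3.2 points under the product there.

In the neighbour flask with 0.20 M of starting complex, 3.18% stays free at 80 min, so the stall ratio gives 13.5% of product. The computed value for that flask is 13.2%.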